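**Plan**

Retrosynthesis: remove the C2 acetate and unmask the 2α,3α-diol; trace the Δ7 olefin with 9α-H back to a Δ8-7β-ol (reductive 1,3-transposition); cut C9–C11 (enol triflate plus a C11–C15 zinc reagent); remove the C8 methyl; open ring A at C2=C3 (metathesis); finally cut C1–C10 and C4–C5.
Enabling feature: C5 and C10 are the β- and α-carbons of a 2-methylcyclohex-2-enone whose carbonyl is C9 (ring B), and ring A divides into a reverse-prenyl arm (C4, C3) on C5 and an allyl arm (C1, C2) on C10.
Forward: ring B comes intact from (R)-carvone, both arms are attached in one flask, ring A closes by metathesis, then the diol, the C8 methyl, the side chain and the olefin shift follow.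
Stereochemistry: the carvone-derived C7 oxygen directs C5 (anti), C5 directs C10 (anti), the trans-decalin sends OsO4 to the α-face, the inverted C7 oxygen passes hydrogen to C9α, and C13 is bought with the half-ester.

Key step: step 4

Remarks: Bicyclic compounds carry labdane numbers (ring A = C1–C5, C10; ring B = C5–C10; chain C11–C15); β is the face of the C10 methyl. The target SMILES reads as the normal labdane: 5α-H, 9α-H, 10β-CH3, 2α-OAc, 3α-OH, 13S. (R)-Monomethyl 3-methylglutarate 19 (the half-ester from pig-liver-esterase hydrolysis of dimethyl 3-methylglutarate) is assumed to be purchasable in enantiopure form.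

**Route**

Step 1
Reactants: 1 (R)-carvone
Product: 4 (R)-5-acetoxy-2-methylcyclohex-2-en-1-one, via methoxy hydroperoxide 2 (not isolated), via peroxyacetate 3 (not isolated)
Conditions: O3, CH2Cl2/MeOH, −78 °C; then Ac2O, Et3N, DMAP (cat.), −10 → 23 °C
Reagents that add atoms: ozone, O=[O+][O-]; methanol, CO
Why: Ozone cleaves only the electron-rich isopropenyl group and methanol traps the carbonyl oxide, and the derived peracetate undergoes Criegee rearrangement with migration of the ring carbon to oxygen with retention, so the former isopropenyl carbon becomes the acetyl group of 4 and the carvone stereocentre is kept.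

Step 2
Reactants: 4 (R)-5-acetoxy-2-methylcyclohex-2-en-1-one
Product: 5 (R)-5-hydroxy-2-methylcyclohex-2-en-1-one
Conditions: K2CO3 (cat.), MeOH, 0 °C
Reagents that add atoms: none
Why: Base-catalysed transesterification (methanolysis) should free the alcohol at 0 °C, where E1cB loss of the β-oxygen is slow, and the stereocentre is not involved.

Step 3
Reactants: 5 (R)-5-hydroxy-2-methylcyclohex-2-en-1-one
Product: 6 (R)-5-(tert-butyldimethylsilyloxy)-2-methylcyclohex-2-en-1-one
Conditions: TBSCl, imidazole, DMF, 23 °C
Reagents that add atoms: tert-butyldimethylsilyl chloride, CC(C)(C)[Si](C)(C)Cl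
Why: Imidazole-promoted silylation of an unhindered secondary alcohol gives the bulky ether that directs the conjugate addition.

Step 4
Reactants: 6 (R)-5-(tert-butyldimethylsilyloxy)-2-methylcyclohex-2-en-1-one; 7 prenyltrimethylsilane [(3-methylbut-2-en-1-yl)trimethylsilane]; 8 allyl bromide
Product: 11 (2S,3S,5R)-2-allyl-5-(tert-butyldimethylsilyloxy)-2-methyl-3-(2-methylbut-3-en-2-yl)cyclohexan-1-one (labdane numbering: 5β reverse-prenyl, 10α allyl, 10β methyl, 7α OTBS), via trimethylsilyl enol ether 9 (not isolated), via lithium enolate 10 (not isolated)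
Conditions: 7, Tf2NH (5 mol%), CH2Cl2, −78 °C; solvent exchange to THF; MeLi, 0 °C; 8, DMPU, −78 → 0 °C
Reagents that add atoms: none
Why: Me3SiNTf2, formed in the flask from Tf2NH and 7, silylates the enone oxygen and the allylsilane attacks C5 through its γ-carbon in an open SE2′ Hosomi–Sakurai conjugate addition, which creates the quaternary C4 and the C4–C5 bond and passes the silyl group on to give enol ether 9 with the double bond fixed at C9=C10. MeLi then cleaves the O–Si bond (regiospecific enolate generation from a silyl enol ether) and lithium enolate 10 is C-allylated at C10 by 8, forming C1–C10; the closest known reaction type is conjugate addition followed by alkylation of the regiospecifically formed enolate. No ring closes in this step. C5 is set by axial attack on the half-chair enone anti to the C7 silyloxy group (the trans rule for 5-substituted cyclohexenones), and C10 by approach of the bromide anti to the new tert-alkyl group on C5, so the methyl ends β and the two olefinic arms trans-diequatorial. The step needs γ- over α-attack of the prenyl unit, 1,4- over 1,2-addition and C- over O-allylation; the first two follow from the SE2′ course of allylsilanes with Lewis-acid-activated enones and the last from a lithium enolate with a soft allylic bromide in THF/DMPU, and because this enolate lies away from C8 it cannot expel the C7 silyloxy group.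

Step 5
Reactants: 11 (2S,3S,5R)-2-allyl-5-(tert-butyldimethylsilyloxy)-2-methyl-3-(2-methylbut-3-en-2-yl)cyclohexan-1-one
Product: 12 trans-fused bicyclic ketone (labdane numbering: C9 ketone, Δ2 olefin, 4,4-dimethyl, 10β-methyl, 5α-H, 7α-OTBS)
Conditions: second-generation Grubbs catalyst RuCl2(=CHPh)(PCy3)(H2IMes) (5 mol%), CH2Cl2, 40 °C
Reagents that add atoms: none
Why: Ring-closing metathesis joins the two terminal vinyl groups held trans-diequatorial on C5 and C10, loss of ethylene drives closure of ring A, and the N-heterocyclic-carbene catalyst still engages the neopentyl vinyl group.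

Step 6
Reactants: 12 trans-fused bicyclic ketone
Product: 13 2α,3α-diol of 12 (C9 ketone, 7α-OTBS, 2α,3α-dihydroxy, 4,4,10β-trimethyl, 5α-H)
Conditions: OsO4 (2 mol%), N-methylmorpholine N-oxide, acetone/H2O, 23 °C
Reagents that add atoms: osmium tetroxide, O=[Os](=O)(=O)=O (carries both new oxygens; re-formed from N-methylmorpholine N-oxide, C[N+]1([O-])CCOCC1, and water, O)
Why: Upjohn dihydroxylation should add both oxygens syn to the α-face of the Δ2 olefin because the axial 4β- and 10β-methyl groups close the β-face, which sets C2 and C3.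

Step 7
Reactants: 13 2α,3α-diol
Product: 14 2α,3α-acetonide of 13 (C9 ketone, 7α-OTBS)
Conditions: Me2C(OMe)2, PPTS, CH2Cl2, 23 °C
Reagents that add atoms: 2,2-dimethoxypropane, COC(C)(C)OC
Why: Acid-catalysed transacetalisation closes the dioxolane on the cis (axial/equatorial) diol and protects both hydroxyls from the bases and oxidant that follow, while the hindered ketone and the silyl ether are left.

Step 8
Reactants: 14 acetonide ketone
Product: 16 C8-methyl derivative of 14 (C8 epimers, which converge in step 9), via lithium enolate 15 (not isolated)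
Conditions: LiN(iPr)2 (LDA), THF, −78 °C; MeI, DMPU, −78 → −40 °C
Reagents that add atoms: iodomethane, CI
Why: Kinetic enolate alkylation, in which C8 is the only enolisable position (C10 is quaternary) and the lithium enolate should be methylated at −78 °C before the β-silyloxy group can leave.

Step 9
Reactants: 16 C8-methyl ketone
Product: 18 enol triflate (C9–OTf, C8=C9, 8-methyl, 7α-OTBS, 2α,3α-acetonide, 5α-H, 10β-methyl), via potassium enolate 17 (not isolated)
Conditions: KN(SiMe3)2 (KHMDS), THF, −78 °C; PhNTf2, −78 → −20 °C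
Reagents that add atoms: N-phenylbis(trifluoromethanesulfonimide), O=S(=O)(N(c1ccccc1)S(=O)(=O)C(F)(F)F)C(F)(F)F
Why: Enolate O-sulfonylation, in which the single α-hydrogen on C8 fixes the tetrasubstituted C8=C9 enolate and PhNTf2 traps it on oxygen at low temperature, so both C8 epimers give the same triflate.

Step 10
Reactants: 19 (R)-monomethyl 3-methylglutarate [(R)-5-methoxy-3-methyl-5-oxopentanoic acid]
Product: 21 (S)-4-methyltetrahydro-2H-pyran-2-one, via hydroxy acid 20 (not isolated)
Conditions: LiBH4, THF, 0 → 40 °C; then 2 M HCl, 23 °C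
Reagents that add atoms: none
Why: Chemoselective ester reduction, in which the acid is held as its unreactive lithium carboxylate while LiBH4 reduces the methyl ester and the δ-hydroxy acid lactonises on acidification, so the former ester carbon becomes C11 and the former acid carbon C15 with the stereocentre untouched.

Step 11
Reactants: 21 (S)-4-methyltetrahydro-2H-pyran-2-one
Product: 23 methyl (R)-5-iodo-3-methylpentanoate, via silyl iodoester 22 (not isolated)
Conditions: Me3SiCl (excess), NaI, MeCN, 60 °C; then MeOH, 23 → 50 °C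
Reagents that add atoms: sodium iodide, [Na+].[I-]; methanol, CO
Why: Lactone cleavage by iodotrimethylsilane made in the flask (O-silylation, then SN2 attack of iodide at the primary O–CH2 carbon), after which HCl/MeOH from the excess chlorosilane esterifies the acid (Fischer esterification).

Step 12
Reactants: 18 enol triflate; 23 methyl (R)-5-iodo-3-methylpentanoate
Product: 25 methyl (13S)-7α-(tert-butyldimethylsilyloxy)-2α,3α-(isopropylidenedioxy)labd-8-en-15-oate, via alkylzinc iodide 24 (not isolated)
Conditions: 23, Zn dust (activated with BrCH2CH2Br/Me3SiCl), LiCl, THF, 40 °C; then 18, Pd(dppf)Cl2 (5 mol%), THF/NMP, 60 °C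
Reagents that add atoms: none
Why: Negishi sp2–sp3 coupling, in which zinc inserts into the primary C–I bond without touching the ester and the wide-bite-angle palladium catalyst should join the alkylzinc to the cyclogeranyl-type enol triflate faster than β-hydride elimination, forming C9–C11.

Step 13
Reactants: 25 methyl (13S)-7α-(tert-butyldimethylsilyloxy)-2α,3α-(isopropylidenedioxy)labd-8-en-15-oate
Product: 26 methyl (13S)-7α-hydroxy-2α,3α-(isopropylidenedioxy)labd-8-en-15-oate
Conditions: Bu4NF, AcOH, THF, 23 → 40 °C
Reagents that add atoms: none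
Why: Fluoride-induced desilylation, buffered with acetic acid so that the methyl ester is not attacked, frees the allylic alcohol while the acetonide stays.

Step 14
Reactants: 26 methyl (13S)-7α-hydroxy-2α,3α-(isopropylidenedioxy)labd-8-en-15-oate
Product: 27 methyl (13S)-2α,3α-(isopropylidenedioxy)-7-oxolabd-8-en-15-oate
Conditions: Dess–Martin periodinane, NaHCO3, CH2Cl2, 23 °C
Reagents that add atoms: none
Why: Dess–Martin oxidation of the allylic alcohol gives the tetrasubstituted enone and erases the C7 configuration, which has served its purpose in step 4.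

Step 15
Reactants: 27 methyl (13S)-2α,3α-(isopropylidenedioxy)-7-oxolabd-8-en-15-oate
Product: 28 methyl (13S)-7β-hydroxy-2α,3α-(isopropylidenedioxy)labd-8-en-15-oate
Conditions: NaBH4, CeCl3·7H2O, MeOH, −78 → −40 °C
Reagents that add atoms: none
Why: Luche 1,2-reduction, in which hydride is expected to add axially from the α-face of the half-chair enone to give the pseudo-equatorial 7β-alcohol, a net inversion of C7.

Step 16
Reactants: 28 methyl (13S)-7β-hydroxy-2α,3α-(isopropylidenedioxy)labd-8-en-15-oate
Product: 31 methyl (13S)-2α,3α-(isopropylidenedioxy)labd-7-en-15-oate, via sulfonylhydrazine 29 (not isolated), via allylic diazene 30 (not isolated)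
Conditions: 2-nitrobenzenesulfonylhydrazide (NBSH), PPh3, DEAD, N-methylmorpholine, −30 → 23 °C
Reagents that add atoms: none
Why: Myers reductive 1,3-transposition, in which Mitsunobu displacement inverts C7 (7β-O to 7α-N), sulfinate loss gives the monoalkyl diazene, and its retro-ene loss of N2 delivers hydrogen suprafacially to the α-face of C9, setting 9α-H (chain β) and moving the olefin to C7=C8.

Step 17
Reactants: 31 methyl (13S)-2α,3α-(isopropylidenedioxy)labd-7-en-15-oate
Product: 32 methyl (13S)-2α,3α-dihydroxylabd-7-en-15-oate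
Conditions: AcOH/H2O (4:1), 45 °C
Reagents that add atoms: none
Why: Mild acetal hydrolysis should release the cis-diol without hydrolysing the methyl ester or isomerising the trisubstituted Δ7 olefin.

Step 18
Reactants: 32 methyl (13S)-2α,3α-dihydroxylabd-7-en-15-oate
Product: 33 methyl (13S)-2α-acetoxy-3α-hydroxylabd-7-en-15-oate (CNP0571009.1)
Conditions: Ac2O (1.1 equiv), pyridine, CH2Cl2, 0 °C
Reagents that add atoms: acetic anhydride, CC(=O)OC(C)=O
Why: Selective acylation, in which the equatorial 2α-hydroxyl should react while the axial 3α-hydroxyl next to the gem-dimethyl carbon C4 is left.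

**Compound list**

1 | (R)-carvone | O=C1C(C)=CC[C@@H](C(C)=C)C1 | starting material
2 | methoxy hydroperoxide from ozonolysis of 1 in methanol (not isolated; new carbinol centre unassigned) | O=C1C(C)=CC[C@@H](C(C)(OC)OO)C1 | intermediate
3 | peroxyacetate of 2 (not isolated) | O=C1C(C)=CC[C@@H](C(C)(OC)OOC(C)=O)C1 | intermediate
4 | (R)-5-acetoxy-2-methylcyclohex-2-en-1-one | O=C1C(C)=CC[C@@H](OC(C)=O)C1 | intermediate
5 | (R)-5-hydroxy-2-methylcyclohex-2-en-1-one | O=C1C(C)=CC[C@@H](O)C1 | intermediate
6 | (R)-5-(tert-butyldimethylsilyloxy)-2-methylcyclohex-2-en-1-one | O=C1C(C)=CC[C@@H](O[Si](C)(C)C(C)(C)C)C1 | intermediate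
7 | prenyltrimethylsilane | CC(C)=CC[Si](C)(C)C | starting material
8 | allyl bromide | C=CCBr | starting material
9 | trimethylsilyl enol ether after conjugate addition (C9–OSiMe3, C9=C10; 5β reverse-prenyl, 7α-OTBS; not isolated) | C[Si](C)(C)OC1=C(C)[C@H](C(C)(C)C=C)C[C@@H](O[Si](C)(C)C(C)(C)C)C1 | intermediate
10 | lithium enolate from 9 (not isolated) | [Li]OC1=C(C)[C@H](C(C)(C)C=C)C[C@@H](O[Si](C)(C)C(C)(C)C)C1 | intermediate
11 | (2S,3S,5R)-2-allyl-5-(tert-butyldimethylsilyloxy)-2-methyl-3-(2-methylbut-3-en-2-yl)cyclohexan-1-one | O=C1C[C@H](O[Si](C)(C)C(C)(C)C)C[C@@H](C(C)(C)C=C)[C@]1(C)CC=C | intermediate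
12 | trans-fused bicyclic ketone (C9 ketone, Δ2, 4,4,10β-trimethyl, 5α-H, 7α-OTBS) | O=C1C[C@H](O[Si](C)(C)C(C)(C)C)C[C@@H]2[C@]1(C)CC=CC2(C)C | intermediate
13 | 2α,3α-diol of 12 | O=C1C[C@H](O[Si](C)(C)C(C)(C)C)C[C@@H]2[C@]1(C)C[C@@H](O)[C@@H](O)C2(C)C | intermediate
14 | 2α,3α-acetonide of 13 | O=C1C[C@H](O[Si](C)(C)C(C)(C)C)C[C@@H]2[C@]1(C)C[C@H]3OC(C)(C)O[C@H]3C2(C)C | intermediate
15 | lithium enolate of 14 (C8=C9; not isolated) | [Li]OC1=C[C@H](O[Si](C)(C)C(C)(C)C)C[C@@H]2[C@]1(C)C[C@H]3OC(C)(C)O[C@H]3C2(C)C | intermediate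
16 | C8-methyl ketone (C8 epimers) | O=C1C(C)[C@H](O[Si](C)(C)C(C)(C)C)C[C@@H]2[C@]1(C)C[C@H]3OC(C)(C)O[C@H]3C2(C)C | intermediate
17 | potassium enolate of 16 (not isolated) | [K]OC1=C(C)[C@H](O[Si](C)(C)C(C)(C)C)C[C@@H]2[C@]1(C)C[C@H]3OC(C)(C)O[C@H]3C2(C)C | intermediate
18 | enol triflate (C9–OTf, Δ8, 8-methyl, 7α-OTBS, 2α,3α-acetonide) | O=S(=O)(OC1=C(C)[C@H](O[Si](C)(C)C(C)(C)C)C[C@@H]2[C@]1(C)C[C@H]3OC(C)(C)O[C@H]3C2(C)C)C(F)(F)F | intermediate
19 | (R)-monomethyl 3-methylglutarate | COC(=O)C[C@H](C)CC(=O)O | starting material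
20 | (S)-5-hydroxy-3-methylpentanoic acid (not isolated) | OCC[C@H](C)CC(=O)O | intermediate
21 | (S)-4-methyltetrahydro-2H-pyran-2-one | O=C1C[C@@H](C)CCO1 | intermediate
22 | trimethylsilyl (R)-5-iodo-3-methylpentanoate (not isolated) | C[Si](C)(C)OC(=O)C[C@@H](C)CCI | intermediate
23 | methyl (R)-5-iodo-3-methylpentanoate | COC(=O)C[C@@H](C)CCI | intermediate
24 | (R)-(5-methoxy-3-methyl-5-oxopentyl)zinc iodide (not isolated) | COC(=O)C[C@@H](C)CC[Zn]I | intermediate
25 | methyl (13S)-7α-(tert-butyldimethylsilyloxy)-2α,3α-(isopropylidenedioxy)labd-8-en-15-oate | COC(=O)C[C@@H](C)CCC1=C(C)[C@H](O[Si](C)(C)C(C)(C)C)C[C@@H]2[C@]1(C)C[C@H]3OC(C)(C)O[C@H]3C2(C)C | intermediate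
26 | methyl (13S)-7α-hydroxy-2α,3α-(isopropylidenedioxy)labd-8-en-15-oate | COC(=O)C[C@@H](C)CCC1=C(C)[C@H](O)C[C@@H]2[C@]1(C)C[C@H]3OC(C)(C)O[C@H]3C2(C)C | intermediate
27 | methyl (13S)-2α,3α-(isopropylidenedioxy)-7-oxolabd-8-en-15-oate | COC(=O)C[C@@H](C)CCC1=C(C)C(=O)C[C@@H]2[C@]1(C)C[C@H]3OC(C)(C)O[C@H]3C2(C)C | intermediate
28 | methyl (13S)-7β-hydroxy-2α,3α-(isopropylidenedioxy)labd-8-en-15-oate | COC(=O)C[C@@H](C)CCC1=C(C)[C@@H](O)C[C@@H]2[C@]1(C)C[C@H]3OC(C)(C)O[C@H]3C2(C)C | intermediate
29 | 7α-N-(2-nitrobenzenesulfonyl)hydrazine from Mitsunobu displacement (not isolated) | COC(=O)C[C@@H](C)CCC1=C(C)[C@H](N(N)S(=O)(=O)c4ccccc4[N+](=O)[O-])C[C@@H]2[C@]1(C)C[C@H]3OC(C)(C)O[C@H]3C2(C)C | intermediate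
30 | 7α-allylic diazene (not isolated) | COC(=O)C[C@@H](C)CCC1=C(C)[C@H](N=N)C[C@@H]2[C@]1(C)C[C@H]3OC(C)(C)O[C@H]3C2(C)C | intermediate
31 | methyl (13S)-2α,3α-(isopropylidenedioxy)labd-7-en-15-oate | COC(=O)C[C@@H](C)CC[C@H]1C(C)=CC[C@@H]2[C@]1(C)C[C@H]3OC(C)(C)O[C@H]3C2(C)C | intermediate
32 | methyl (13S)-2α,3α-dihydroxylabd-7-en-15-oate | COC(=O)C[C@@H](C)CC[C@H]1C(C)=CC[C@@H]2[C@]1(C)C[C@@H](O)[C@@H](O)C2(C)C | intermediate
33 | methyl (13S)-2α-acetoxy-3α-hydroxylabd-7-en-15-oate (CNP0571009.1) | COC(=O)C[C@@H](C)CC[C@H]1C(C)=CC[C@H]2C(C)(C)[C@H](O)[C@H](OC(C)=O)C[C@]12C | target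

**Step count and risks**

Total: 18 steps. Longest linear sequence: 16 steps (steps 1–9 and 12–18); steps 10–11 prepare the side-chain iodide.

Steps most likely to fail:

1. Step 4. The crowded tetrasubstituted enolate 10, next to a carbon carrying a tert-alkyl group, may undergo O-allylation or proton transfer instead of C-allylation. Fallback: starting again from 6 and passing through 9 and 10 as before, the enolate is trapped on oxygen with allyl chloroformate to give the allyl enol carbonate F1. F1 is isolated and treated with Pd2(dba)3/PPh3 in THF (Tsuji decarboxylative allylation, zerovalent palladium). Loss of CO2 regenerates the same enolate regiospecifically as its π-allylpalladium ion pair, which should recombine at C10 anti to the C5 substituent and rejoin the route at 11.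

2. Step 8. The axial C7 silyloxy group is aligned with the C8=C9 enolate and may be expelled (E1cB) before methylation. Fallback: from 14 the silyl ether is cleaved (HF·pyridine, THF) to the 7α-hydroxy ketone F2. Two equivalents of LiN(iPr)2 convert F2 into the dilithium alkoxide enolate F3, in which oxide cannot act as a leaving group (dianion alkylation of the Fráter–Seebach type). MeI then methylates C8 to give the 7α-hydroxy-8-methyl ketone F4, and TBSOTf/2,6-lutidine restores the silyl ether, rejoining the route at 16.

3. Step 16. The Mitsunobu displacement at the C7 carbinol, flanked by the tetrasubstituted olefin, may be too slow, so that the sulfonyl hydrazide decomposes first. Fallback: from 28 the 7β-formate F5 is prepared (acetic formic anhydride, pyridine) and heated with Pd(OAc)2/PBu3 in dioxane (Tsuji formate hydrogenolysis). Palladium ionises the formate from the α-face, anti to the leaving group, CO2 is lost, and hydride passes from the metal to the more substituted terminus C9 on that same face. This should give 9α-H and the Δ7 olefin, rejoining the route at 31.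

Further compounds
F1 | step 4 | allyl enol carbonate of enolate 10 (allyl carbonate on the C9 oxygen, C9=C10, 5β reverse-prenyl, 7α-OTBS) | C=CCOC(=O)OC1=C(C)[C@H](C(C)(C)C=C)C[C@@H](O[Si](C)(C)C(C)(C)C)C1
F2 | step 8 | 7α-hydroxy ketone (14 without the silyl group) | O=C1C[C@H](O)C[C@@H]2[C@]1(C)C[C@H]3OC(C)(C)O[C@H]3C2(C)C
F3 | step 8 | dilithium alkoxide enolate of F2 | [Li]OC1=C[C@H](O[Li])C[C@@H]2[C@]1(C)C[C@H]3OC(C)(C)O[C@H]3C2(C)C
F4 | step 8 | 7α-hydroxy-8-methyl ketone (C8 epimers) | O=C1C(C)[C@H](O)C[C@@H]2[C@]1(C)C[C@H]3OC(C)(C)O[C@H]3C2(C)C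
F5 | step 16 | methyl (13S)-7β-formyloxy-2α,3α-(isopropylidenedioxy)labd-8-en-15-oate | COC(=O)C[C@@H](C)CCC1=C(C)[C@@H](OC=O)C[C@@H]2[C@]1(C)C[C@H]3OC(C)(C)O[C@H]3C2(C)C
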